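The bond on which everything rests joins the gem-dimethyl carbon (C11) to its cyclobutane neighbour (C10). A linear, enantioenriched dienynoic acid is folded by an intramolecular vinylketene–alkene [2+2] into the bicyclo[3.1.1]heptane: cyclobutane C4–C5–C10–C9, three-carbon bridge C6–C8, ketone at C10, axial ethynyl on C4. Acylation and semi-reduction turn the alkyne into a cross-conjugated dienone arm. A copper hydride reductive aldol then closes the seven-membered ring C1–C2–C3–C4–C9–C10–C11. The enolate carbon C11 can reach the C10 ketone only along the C4 tether, so the quaternary centre and the C10 configuration are fixed together. The ring alkene C2=C3 later becomes the cis-diol.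

Key step: step 9

Remarks on the chemistry (stated before the steps):
- Skeleton numbering used throughout (not IUPAC): C1 = CH–O-angeloyl, C2 = CH–O-isovaleryl, C3 = CH–OH, C4 = cyclobutane C(CH3), C5 = cyclobutane CH next to the ketone, C6 = C=O, C7 = =CH, C8 = =C(CH3), C9 = cyclobutane CH next to C8, C10 = cyclobutane CH bearing C11, C11 = C(CH3)2. "Bridge face" is the cyclobutane face carrying the C6–C8 bridge; "far face" is the opposite one.
- Chain carbons C1–C9 of acid 8 become skeleton C10, C9, C8, C7, C6, C5, C4, C3, C2 in that order. Methacryloyl chloride supplies C1, C11 and both C11 methyls.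
- Assumption: the (S,S) enantiomer of the bisphosphoramide is taken to be the one that sends the dienol ether to the Si face of aldehyde 2. If the facial sense is the reverse, its mirror image is used.
- Assumption: step 6 may also give some of the endocyclic C7=C8 isomer of 11. Both isomers converge at enone 24, and only the exocyclic isomer is written.

Step 1
Reactants: 1 (2E)-3-methylpent-2-en-4-yn-1-ol
Product: 2 (2E)-3-methylpent-2-en-4-ynal
Conditions: MnO2 (activated, excess), CH2Cl2, rt
Reagents that add atoms: none
Why: Allylic oxidation with MnO2 should convert the primary allylic alcohol into the conjugated aldehyde without touching the alkyne or the E geometry.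

Step 2
Reactants: 3 methyl 3-methylbut-2-enoate
Product: 5 silyl dienol ether, via lithium dienolate 4 (not isolated)
Conditions: LDA, THF, –78 °C; then TBSCl, DMPU, –78 °C to rt
Reagents that add atoms: tert-butyldimethylsilyl chloride, CC(C)(C)[Si](C)(C)Cl
Why: γ-Deprotonation of the senecioate and O-silylation of the dienolate (silyl ketene acetal formation) should give the vinylogous nucleophile; no stereocenter is formed.

Step 3
Reactants: 2 enynal; 5 silyl dienol ether
Product: 6 methyl (2E,5S,6E)-5-hydroxy-3,7-dimethylnona-2,6-dien-8-ynoate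
Conditions: SiCl4 (1.1 equiv), (S,S)-bisphosphoramide derived from 2,2'-diamino-1,1'-binaphthyl (5 mol %), i-Pr2NEt (10 mol %), CH2Cl2, –78 °C; aq. NaHCO3
Reagents that add atoms: none
Why: In this catalytic enantioselective vinylogous Mukaiyama aldol addition the dienol ether should react at its γ-carbon to give the E-enoate, and catalyst-controlled Si-face attack on the aldehyde sets the carbinol carbon (chain C5, future C6) as S.

Step 4
Reactants: 6 hydroxy ester
Product: 7 silyl ether of 6
Conditions: TBSCl, imidazole, DMF, rt
Reagents that add atoms: tert-butyldimethylsilyl chloride, CC(C)(C)[Si](C)(C)Cl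
Why: Standard silylation of a secondary alcohol should protect the future C6 oxygen and make it the bulky control element for step 6.

Step 5
Reactants: 7 silyloxy ester
Product: 8 (2E,5S,6E)-5-[(tert-butyldimethylsilyl)oxy]-3,7-dimethylnona-2,6-dien-8-ynoic acid
Conditions: LiOH·H2O, THF/MeOH/H2O, rt; then dilute HCl to pH 4 at 0 °C
Reagents that add atoms: lithium hydroxide, [Li+].[OH-]
Why: Saponification of the methyl ester under mild conditions should leave the silyl ether and the stereocenter untouched.

Step 6
Reactants: 8 dienynoic acid
Product: 11 bicyclic ethynyl cyclobutanone, via acid chloride 9 (not isolated), via vinylketene 10 (not isolated)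
Conditions: 1-chloro-N,N,2-trimethylprop-1-en-1-amine (Ghosez reagent), CH2Cl2, 0 °C; then slow addition to Et3N (3 equiv), toluene, 110 °C, high dilution
Reagents that add atoms: none
Why: In this intramolecular vinylketene–alkene [2+2] cycloaddition (the chrysanthenone-type closure) the ketene carbonyl carbon (future C10) should bond to the CH alkene carbon (future C5) and the ketene α-carbon (future C9) to the cation-stabilizing methyl/ethynyl carbon (future C4), giving the bridged bicyclo[3.1.1] system; the E-alkene geometry places the methyl on the bridge face and the ethynyl on the far face, and the silyloxy stereocenter selects the alkene face through 1,3-allylic strain (its hydrogen eclipses the cis-methyl, the tether lies on one face and the silyloxy group on the other), so C4, C5 and C9 all follow from it.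

Step 7
Reactants: 11 bicyclic ethynyl cyclobutanone
Product: 12 ynone
Conditions: methacryloyl chloride (1.5 equiv), PdCl2(PPh3)2 (2 mol %), CuI (4 mol %), Et3N, THF, rt
Reagents that add atoms: methacryloyl chloride, CC(=C)C(=O)Cl
Why: The acyl Sonogashira coupling of a terminal alkyne with an acid chloride should install C1 and C11 under conditions that the non-enolizable cyclobutanone tolerates.

Step 8
Reactants: 12 ynone
Product: 13 (Z)-dienone
Conditions: H2 (1 atm), Lindlar catalyst (Pd on CaCO3 poisoned with Pb(OAc)2), quinoline, EtOAc, 0 °C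
Reagents that add atoms: none
Why: Lindlar semi-hydrogenation adds hydrogen syn to the alkyne and should give the Z-enone that the ring needs, while the poisoned catalyst spares the 1,1-disubstituted alkenes.

Step 9
Reactants: 13 (Z)-dienone
Product: 16 tricyclic aldol, via copper enolate 14 (not isolated), via copper aldolate 15 (not isolated)
Conditions: [(Ph3P)CuH]6 (0.2 equiv of hexamer, 1.2 equiv of hydride), toluene/THF, –40 to 0 °C; aq. NH4Cl
Reagents that add atoms: none
Why: Hydride from the copper hydride cluster adds to the unhindered CH2 terminus of the isopropenyl ketone and gives copper enolate 14 regiospecifically at C11, which adds to the strained C10 cyclobutanone to give aldolate 15, protonated on work-up. The closest known reaction type is the reductive aldol cyclization of keto-enones with this reagent (a conjugate reduction followed by an intramolecular aldol addition). The ring closed is the seven-membered ring C1–C2–C3–C4–C9–C10–C11, by a 7-(enolendo)-exo-trig closure in which the C11=C1 enolate and the cis C2=C3 alkene lie inside the forming ring. The new stereocenter C10 is controlled by the tether: the arm is axial on C4 and reaches only the far-face lobe of the C10 carbonyl, so C11 ends axial and the hydroxyl outside, while C11 becomes quaternary without a stereochemical issue. The step needs conjugate hydride delivery to the isopropenyl terminus rather than to the Z-enone β-carbon C3 or to either carbonyl; C3 is neopentylic and shielded by the quaternary C4, and phosphine copper hydride prefers 1,4- over 1,2-reduction. Cyclization rather than simple protonation of the enolate should be favoured by the release of cyclobutanone angle strain on addition.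

Step 10
Reactants: 16 tricyclic aldol
Product: 17 C10 methyl oxalate
Conditions: methyl chlorooxoacetate, pyridine, DMAP (cat.), CH2Cl2, 0 to 40 °C
Reagents that add atoms: methyl chlorooxoacetate, COC(=O)C(=O)Cl
Why: Acylation with a small, very reactive acid chloride under amine (not alkoxide) conditions should convert the tertiary alcohol into a radical precursor without triggering a retro-aldol.

Step 11
Reactants: 17 C10 methyl oxalate
Product: 18 C1 allylic alcohol
Conditions: (S)-2-methyl-CBS-oxazaborolidine (0.5 equiv), catecholborane, toluene, –78 °C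
Reagents that add atoms: none
Why: The Corey–Bakshi–Shibata reduction should deliver hydride 1,2 under catalyst control, with the quaternary C11 as the large and the sp2 C2 as the small substituent, which sets C1; the nearly mirror-symmetric core offers no bias of its own.

Step 12
Reactants: 18 C1 allylic alcohol
Product: 19 deoxygenated allylic alcohol
Conditions: Bu3SnH, AIBN (cat.), toluene, 110 °C
Reagents that add atoms: none
Why: In this Barton-type radical deoxygenation of a tertiary methyl oxalate the C10 radical sits at a bridgehead of the new bicyclo[4.1.1] system and can take hydrogen only on its open outer lobe, so C10 keeps the configuration fixed in step 9; syn-elimination is impossible because every β-position is a bridgehead or quaternary.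

Step 13
Reactants: 19 deoxygenated allylic alcohol
Product: 21 C1 angelate, via lithium alkoxide 20 (not isolated)
Conditions: LiHMDS, THF, –78 °C; then angelic anhydride, –78 to 0 °C
Reagents that add atoms: angelic anhydride, C/C=C(/C)C(=O)OC(=O)/C(C)=C\C
Why: Acylation of the preformed alkoxide at low temperature should esterify the hindered C1 hydroxyl without the Z-to-E isomerization that nucleophilic acylation catalysts cause in angelates.

Step 14
Reactants: 21 C1 angelate
Product: 22 C6 alcohol
Conditions: HF·pyridine, pyridine/THF, 0 °C to rt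
Reagents that add atoms: none
Why: Buffered fluoride desilylation should free the C6 hydroxyl while leaving the allylic angelate in place.

Step 15
Reactants: 22 C6 alcohol
Product: 24 enone, via β,γ-unsaturated ketone 23 (not isolated)
Conditions: Dess–Martin periodinane, NaHCO3, CH2Cl2, 0 °C to rt; then DBU (0.2 equiv), 0 °C
Reagents that add atoms: none
Why: Dess–Martin oxidation gives the C6 ketone, and base-mediated migration of the exocyclic alkene into conjugation (via the dienolate) should give the trisubstituted C7=C8 enone, which also destroys the C6 stereocenter that has done its work.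

Step 16
Reactants: 24 enone
Product: 25 C2,C3-diol
Conditions: OsO4 (5 mol %), NMO, acetone/H2O, 0 °C to rt
Reagents that add atoms: N-methylmorpholine N-oxide, C[N+]1([O-])CCOCC1; water, O
Why: Upjohn dihydroxylation should add syn to the cis-disubstituted ring alkene (the enone and angelate alkenes are electron-poor and trisubstituted) from the face anti to the allylic C1 acyloxy group, setting C2 and C3 cis to each other and trans to the C1 oxygen.

Step 17
Reactants: 25 C2,C3-diol
Product: 26 target CNP0128158.1
Conditions: isovaleryl chloride (1.1 equiv), 2,4,6-collidine, CH2Cl2, –40 to –10 °C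
Reagents that add atoms: 3-methylbutanoyl chloride, CC(C)CC(=O)Cl
Why: Site-selective acylation should take place at the ordinary secondary C2 hydroxyl and not at the neopentylic C3 hydroxyl next to the quaternary C4, and the hindered pyridine base at low temperature should not isomerize the angelate.

Compound list
1 | (2E)-3-methylpent-2-en-4-yn-1-ol | OC/C=C(\C)C#C | starting material
2 | (2E)-3-methylpent-2-en-4-ynal | O=C/C=C(\C)C#C | intermediate
3 | methyl 3-methylbut-2-enoate | COC(=O)C=C(C)C | starting material
4 | lithium 1-methoxy-3-methylbuta-1,3-dien-1-olate (ketene acetal geometry immaterial) | [Li]OC(OC)=CC(C)=C | intermediate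
5 | tert-butyl[(1-methoxy-3-methylbuta-1,3-dien-1-yl)oxy]dimethylsilane (geometry immaterial) | COC(O[Si](C)(C)C(C)(C)C)=CC(C)=C | intermediate
6 | methyl (2E,5S,6E)-5-hydroxy-3,7-dimethylnona-2,6-dien-8-ynoate | COC(=O)/C=C(\C)C[C@H](O)/C=C(\C)C#C | intermediate
7 | methyl (2E,5S,6E)-5-[(tert-butyldimethylsilyl)oxy]-3,7-dimethylnona-2,6-dien-8-ynoate | COC(=O)/C=C(\C)C[C@H](O[Si](C)(C)C(C)(C)C)/C=C(\C)C#C | intermediate
8 | (2E,5S,6E)-5-[(tert-butyldimethylsilyl)oxy]-3,7-dimethylnona-2,6-dien-8-ynoic acid | OC(=O)/C=C(\C)C[C@H](O[Si](C)(C)C(C)(C)C)/C=C(\C)C#C | intermediate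
9 | acid chloride of 8 | ClC(=O)/C=C(\C)C[C@H](O[Si](C)(C)C(C)(C)C)/C=C(\C)C#C | intermediate
10 | vinylketene, (5S,6E)-5-[(tert-butyldimethylsilyl)oxy]-7-methyl-3-methylidenenona-1,6-dien-8-yn-1-one | O=C=CC(=C)C[C@H](O[Si](C)(C)C(C)(C)C)/C=C(\C)C#C | intermediate
11 | (2S)-2-[(tert-butyldimethylsilyl)oxy]-7-ethynyl-7-methyl-4-methylidenebicyclo[3.1.1]heptan-6-one; skeleton: C10 ketone, C6 silyloxy pointing to the C10 side, C8 methylidene, C4 methyl on the bridge face, C4 ethynyl on the far face | C#C[C@@]1(C)[C@@H]2[C@@H](O[Si](C)(C)C(C)(C)C)CC(=C)[C@H]1C2=O | intermediate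
12 | ynone: 11 with the C4 ethynyl acylated to C≡C–C(=O)–C(CH3)=CH2 | CC(=C)C(=O)C#C[C@@]1(C)[C@@H]2[C@@H](O[Si](C)(C)C(C)(C)C)CC(=C)[C@H]1C2=O | intermediate
13 | (Z)-dienone: 12 with the alkyne reduced to the cis C2=C3 alkene | CC(=C)C(=O)/C=C\[C@@]1(C)[C@@H]2[C@@H](O[Si](C)(C)C(C)(C)C)CC(=C)[C@H]1C2=O | intermediate
14 | copper enolate of 13 (C11=C1–O–Cu, phosphine-ligated) | CC(C)=C(O[Cu])/C=C\[C@@]1(C)[C@@H]2[C@@H](O[Si](C)(C)C(C)(C)C)CC(=C)[C@H]1C2=O | intermediate
15 | copper aldolate of 16 (C10–O–Cu) | O=C1C=C[C@@]2(C)[C@@H]3[C@@H](O[Si](C)(C)C(C)(C)C)CC(=C)[C@H]2[C@]3(O[Cu])C1(C)C | intermediate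
16 | tricyclic aldol: C1 ketone conjugated with cis C2=C3, C10 tertiary hydroxyl on the outer position, C11 gem-dimethyl, C6 silyloxy, C8 methylidene, C4 methyl | O=C1C=C[C@@]2(C)[C@@H]3[C@@H](O[Si](C)(C)C(C)(C)C)CC(=C)[C@H]2[C@]3(O)C1(C)C | intermediate
17 | C10 methyl oxalate of 16 | O=C1C=C[C@@]2(C)[C@@H]3[C@@H](O[Si](C)(C)C(C)(C)C)CC(=C)[C@H]2[C@]3(OC(=O)C(=O)OC)C1(C)C | intermediate
18 | C1 allylic alcohol (C1 R) carrying the C10 methyl oxalate | O[C@@H]1C=C[C@@]2(C)[C@@H]3[C@@H](O[Si](C)(C)C(C)(C)C)CC(=C)[C@H]2[C@]3(OC(=O)C(=O)OC)C1(C)C | intermediate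
19 | deoxygenated allylic alcohol: C10–H, C1–OH, C2=C3, C6 silyloxy, C8 methylidene | O[C@@H]1C=C[C@@]2(C)[C@@H]3[C@@H](O[Si](C)(C)C(C)(C)C)CC(=C)[C@H]2[C@@H]3C1(C)C | intermediate
20 | lithium alkoxide of 19 | [Li]O[C@@H]1C=C[C@@]2(C)[C@@H]3[C@@H](O[Si](C)(C)C(C)(C)C)CC(=C)[C@H]2[C@@H]3C1(C)C | intermediate
21 | C1 angelate of 19 | C/C=C(/C)C(=O)O[C@@H]1C=C[C@@]2(C)[C@@H]3[C@@H](O[Si](C)(C)C(C)(C)C)CC(=C)[C@H]2[C@@H]3C1(C)C | intermediate
22 | C6 alcohol: 21 without the silyl group | C/C=C(/C)C(=O)O[C@@H]1C=C[C@@]2(C)[C@@H]3[C@@H](O)CC(=C)[C@H]2[C@@H]3C1(C)C | intermediate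
23 | β,γ-unsaturated ketone: C6 ketone with the C8 methylidene still exocyclic | C/C=C(/C)C(=O)O[C@@H]1C=C[C@@]2(C)[C@@H]3C(=O)CC(=C)[C@H]2[C@@H]3C1(C)C | intermediate
24 | enone: C6 ketone, C7=C8 with methyl on C8, C1 angelate, C2=C3 | C/C=C(/C)C(=O)O[C@@H]1C=C[C@@]2(C)[C@@H]3C(=O)C=C(C)[C@H]2[C@@H]3C1(C)C | intermediate
25 | C2,C3-diol: hydroxyls cis to each other and trans to the C1 angelate | C/C=C(/C)C(=O)O[C@@H]1[C@@H](O)[C@@H](O)[C@@]2(C)[C@@H]3C(=O)C=C(C)[C@H]2[C@@H]3C1(C)C | intermediate
26 | CNP0128158.1: C1 angelate, C2 isovalerate, C3 hydroxyl | C/C=C(/C)C(=O)O[C@@H]1[C@@H](OC(=O)CC(C)C)[C@@H](O)[C@@]2(C)[C@@H]3C(=O)C=C(C)[C@H]2[C@@H]3C1(C)C | target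

Total step count: 17. Longest linear sequence: 16 steps (steps 1 and 3 to 17); step 2 is a one-step side branch.

Steps most likely to fail

Step 9 (key step). The hydride may be transferred 1,2 to the strained cyclobutanone, or the congested aldol addition may revert so that the copper enolate is simply protonated on work-up. Free phosphine could also isomerize the Z-enone to the E-isomer, which cannot close. The fallback separates enolate formation from ring closure; it sets out from 13 and comes back at 16. Rhodium-catalyzed 1,4-hydrosilylation of the isopropenyl ketone (Et3SiH, RhCl(PPh3)3, benzene, 50 °C) should give the triethylsilyl enol ether F1. An intramolecular Mukaiyama aldol addition (TiCl4, CH2Cl2, –78 °C), which traps the adduct as a titanium chelate and does not revert at that temperature, should then give 16.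

Step 6. The alkene is attenuated by the ethynyl group and by two allylic positions and may be too poor a nucleophile. The vinylketene would then dimerize, or the allylic silyl ether would ionize at 110 °C before cycloaddition. The fallback uses a more electrophilic cumulene; it sets out from 8 and comes back at 11. Amide coupling (dimethylamine hydrochloride, EDC, HOBt, i-Pr2NEt) should give the N,N-dimethylamide F2. Activation with Tf2O and 2,4,6-collidine in 1,2-dichloroethane (0 to 80 °C) generates the vinylketeniminium ion, whose intramolecular [2+2] should give the cyclobutaniminium triflate F3 with the same regiochemistry and facial control. Hydrolysis with aqueous NaHCO3 gives 11.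

Step 10. Acylation may stall at the tertiary hydroxyl, which is flanked by two bridgeheads, the quaternary C11 and the neighbouring silyl ether, or the base may open the aldol by retro-aldol cleavage. The fallback removes the ketone first and uses a smaller electrophile on the alkoxide; it sets out from 16 and comes back at 19. CBS reduction as in step 11 should give the diol F4, and TESCl with imidazole should silylate only the secondary hydroxyl to give the C1 triethylsilyl ether F5. With no carbonyl left for a retro-aldol, KHMDS, CS2 and then MeI should give the tertiary S-methyl xanthate F6, which cannot undergo syn-elimination. Barton–McCombie reduction (Bu3SnH, AIBN, toluene, 110 °C) gives the C10–H silyl ether F7, and PPTS in MeOH removes the triethylsilyl group selectively to return 19.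

Further compounds
F1 | step 9 | triethylsilyl enol ether of 13 (C11=C1–O–SiEt3, cis C2=C3, C10 cyclobutanone) | CC(C)=C(O[Si](CC)(CC)CC)/C=C\[C@@]1(C)[C@@H]2[C@@H](O[Si](C)(C)C(C)(C)C)CC(=C)[C@H]1C2=O
F2 | step 6 | (2E,5S,6E)-5-[(tert-butyldimethylsilyl)oxy]-N,N,3,7-tetramethylnona-2,6-dien-8-ynamide | CN(C)C(=O)/C=C(\C)C[C@H](O[Si](C)(C)C(C)(C)C)/C=C(\C)C#C
F3 | step 6 | cyclobutaniminium triflate corresponding to 11 (C10=N+(CH3)2) | C#C[C@@]1(C)[C@@H]2[C@@H](O[Si](C)(C)C(C)(C)C)CC(=C)[C@H]1C2=[N+](C)C.[O-]S(=O)(=O)C(F)(F)F
F4 | step 10 | tricyclic diol (C1–OH, C10–OH, C2=C3, C6 silyloxy, C8 methylidene) | O[C@@H]1C=C[C@@]2(C)[C@@H]3[C@@H](O[Si](C)(C)C(C)(C)C)CC(=C)[C@H]2[C@]3(O)C1(C)C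
F5 | step 10 | C1 triethylsilyl ether of F4 | CC[Si](CC)(CC)O[C@@H]1C=C[C@@]2(C)[C@@H]3[C@@H](O[Si](C)(C)C(C)(C)C)CC(=C)[C@H]2[C@]3(O)C1(C)C
F6 | step 10 | C10 S-methyl xanthate of F5 | CC[Si](CC)(CC)O[C@@H]1C=C[C@@]2(C)[C@@H]3[C@@H](O[Si](C)(C)C(C)(C)C)CC(=C)[C@H]2[C@]3(OC(=S)SC)C1(C)C
F7 | step 10 | C1 triethylsilyl ether of 19 | CC[Si](CC)(CC)O[C@@H]1C=C[C@@]2(C)[C@@H]3[C@@H](O[Si](C)(C)C(C)(C)C)CC(=C)[C@H]2[C@@H]3C1(C)C
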